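**Retrosynthetic overview**
- Target ⇒ its 6,8-di-O-methyl ether (last step: O-demethylation).
- Side chain C1'–C2' bond ⇒ olefin cross-metathesis then hydrogenation between (S)-6,8-dimethoxy-3-vinylisochroman-1-one and (S)-undec-1-en-6-ol.
- Key disconnection: the lactone C3–O bond ⇒ enantioselective palladium-catalysed allylic C–H acyloxylation of 2-(but-3-enyl)-4,6-dimethoxybenzoic acid. This sets C3 and closes the lactone, the only ring made in the route; the benzene ring is bought.
- The butenyl acid ⇒ 2,4-dimethoxy-6-methylbenzoic acid + allyl bromide (lateral lithiation). The undecenol ⇒ resolved 1,2-epoxyheptane + but-3-enyl Grignard (sets C6').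

Assumption: the target is read as (3R)-6,8-dihydroxy-3-[(6S)-6-hydroxyundecyl]isochroman-1-one. The sense of induction of the new lactonisation cannot be predicted, so the ligand antipode that gives the (S)-vinyl lactone is fixed after one trial run.

**Step 1**
Reactants: 1 racemic 1,2-epoxyheptane (2-pentyloxirane)
Product: 2 (S)-1,2-epoxyheptane
Conditions: (S,S)-(salen)Co(OAc) (0.5 mol %), H2O (0.55 equiv), neat, 0 °C → rt, 18 h; distil
Reagents that add atoms: none
Why: Jacobsen hydrolytic kinetic resolution, in which the trivalent cobalt salen acetate hydrolyses the (R)-epoxide selectively and leaves the (S)-epoxide in high ee, which fixes the future C6' carbinol centre.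

**Step 2**
Reactants: 2 (S)-1,2-epoxyheptane; 3 but-3-enylmagnesium bromide (commercial THF solution)
Product: 4 (S)-undec-1-en-6-ol
Conditions: CuI (10 mol %), THF, −40 → 0 °C; then H2O
Reagents that add atoms: none
Why: Copper-catalysed Grignard opening of a terminal epoxide (SN2 at the CH2 carbon) leaves the stereocentre untouched, and the descriptor stays S because the new alkenyl chain outranks pentyl.

**Step 3**
Reactants: 5 2,4-dimethoxy-6-methylbenzoic acid; 6 allyl bromide
Product: 8 2-(but-3-en-1-yl)-4,6-dimethoxybenzoic acid, via dilithiated benzoate dianion 7 (not isolated)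
Conditions: LiN(iPr)2 (2.3 equiv, commercial solution), THF, −78 → 0 °C; then 6 (1.3 equiv), −78 °C → rt; 1 M HCl work-up
Reagents that add atoms: none
Why: Lateral (benzylic) lithiation of an ortho-toluic acid as its carboxylate dianion, followed by SN2 C-allylation of the benzylic carbanion, which is far more nucleophilic than the lithium carboxylate oxygen.

**Step 4**
Reactants: 8 2-(but-3-en-1-yl)-4,6-dimethoxybenzoic acid
Product: 9 (S)-6,8-dimethoxy-3-vinylisochroman-1-one
Conditions: Pd(OAc)2 (10 mol %), chiral aryl sulfoxide–oxazoline ligand (ArSOX type, tert-leucinol-derived, 12 mol %), 2,6-dimethyl-1,4-benzoquinone (1.5 equiv), toluene (0.1 M), 45 °C, 48 h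
Reagents that add atoms: none
Why: Proposed new method: enantioselective intramolecular allylic C–H acyloxylation of a benzoic acid, in which ligand-bound divalent palladium cleaves the homobenzylic allylic C–H bond (its carboxylate acting as internal base) to give a π-allylpalladium carboxylate, the tethered benzoate forms the C3–O bond at the internal allyl terminus (six-membered ring favoured over eight) inside the chiral ligand pocket so that this C–O bond formation sets C3 as S, and the quinone promotes the functionalisation and reoxidises zerovalent palladium fast enough that the allylic lactone is not re-ionised and racemised; the closest known reaction types are the palladium/sulfoxide–oxazoline-catalysed enantioselective allylic C–H etherification of the analogous benzylic alcohols to 3-vinylisochromans and the racemic palladium/bis-sulfoxide allylic C–H lactonisation of alkenoic acids.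

**Step 5**
Reactants: 9 (S)-6,8-dimethoxy-3-vinylisochroman-1-one; 4 (S)-undec-1-en-6-ol (2 equiv)
Product: 11 (3R)-3-[(6S)-6-hydroxyundecyl]-6,8-dimethoxyisochroman-1-one, via cross-metathesis alkene 10 (not isolated)
Conditions: second-generation Grubbs catalyst (5 mol %), CH2Cl2, 40 °C, 12 h; then solvent switch to EtOAc, PtO2 (5 mol %), H2 (1 atm), rt, same pot
Reagents that add atoms: none
Why: Olefin cross-metathesis of a vinyl lactone with an unhindered terminal alkene (ethene is lost) followed by platinum-catalysed alkene hydrogenation, which avoids allylic C–O hydrogenolysis and double-bond migration; neither stereocentre is touched, and the C3 descriptor changes from S to R only because the saturated chain now ranks below C4.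

**Step 6**
Reactants: 11 (3R)-3-[(6S)-6-hydroxyundecyl]-6,8-dimethoxyisochroman-1-one
Product: 12 (3R)-6,8-dihydroxy-3-[(6S)-6-hydroxyundecyl]isochroman-1-one (CNP0198395.1)
Conditions: BBr3 (5 equiv), CH2Cl2, −78 → 0 °C, 3 h; then H2O
Reagents that add atoms: none
Why: Lewis acid O-demethylation of aryl methyl ethers by BBr3, in which the lactone survives and the secondary alcohol is held as a borate ester at ≤ 0 °C and returned on hydrolysis, with no stereocentre involved.

**Compound list**
1 | racemic 1,2-epoxyheptane | CCCCCC1CO1 | starting material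
2 | (S)-1,2-epoxyheptane | CCCCC[C@H]1CO1 | intermediate
3 | but-3-enylmagnesium bromide | C=CCC[Mg]Br | starting material
4 | (S)-undec-1-en-6-ol | CCCCC[C@H](O)CCCC=C | intermediate
5 | 2,4-dimethoxy-6-methylbenzoic acid | Cc1cc(OC)cc(OC)c1C(=O)O | starting material
6 | allyl bromide | C=CCBr | starting material
7 | lithium 2-(lithiomethyl)-4,6-dimethoxybenzoate (dianion) | [Li]Cc1cc(OC)cc(OC)c1C(=O)O[Li] | intermediate
8 | 2-(but-3-en-1-yl)-4,6-dimethoxybenzoic acid | C=CCCc1cc(OC)cc(OC)c1C(=O)O | intermediate
9 | (S)-6,8-dimethoxy-3-vinylisochroman-1-one | C=C[C@@H]1Cc2cc(OC)cc(OC)c2C(=O)O1 | intermediate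
10 | (3S)-3-[(1E,6S)-6-hydroxyundec-1-en-1-yl]-6,8-dimethoxyisochroman-1-one | CCCCC[C@H](O)CCC/C=C/[C@@H]1Cc2cc(OC)cc(OC)c2C(=O)O1 | intermediate
11 | (3R)-3-[(6S)-6-hydroxyundecyl]-6,8-dimethoxyisochroman-1-one | CCCCC[C@H](O)CCCCC[C@@H]1Cc2cc(OC)cc(OC)c2C(=O)O1 | intermediate
12 | (3R)-6,8-dihydroxy-3-[(6S)-6-hydroxyundecyl]isochroman-1-one | CCCCC[C@H](O)CCCCC[C@@H]1Cc2cc(O)cc(O)c2C(=O)O1 | target

**Totals**
Total steps: 6. Longest linear sequence: 4 steps (5 → 8 → 9 → 11 → 12; the branch 1 → 2 → 4 → 11 → 12 is equally long).

**Steps most likely to fail, with fallbacks**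

Step 4 (the proposed new lactonisation). The risks are low enantioselectivity with a carboxylate nucleophile, erosion of ee if zerovalent palladium re-ionises the allylic lactone, and β-hydride elimination to the aryl diene. The fallback uses known chemistry and sets out from 8. The acid is reduced with LiAlH4 (THF, 0 °C → reflux) to [2-(but-3-en-1-yl)-4,6-dimethoxyphenyl]methanol F3. This benzylic alcohol is cyclised by the established Pd(OAc)2/aryl sulfoxide–oxazoline/2,6-dimethylbenzoquinone enantioselective allylic C–H etherification (toluene, 45 °C) to (S)-6,8-dimethoxy-3-vinylisochroman F4. The C1 methylene, which is benzylic, α to oxygen and on an electron-rich ring, is then oxidised with pyridinium chlorochromate [C5H5NH][CrO3Cl] in CH2Cl2 at reflux to the lactone. The fallback comes back to the route at 9.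

Step 6 (BBr3 with a free secondary alcohol). The risks are conversion of the C6' alcohol into the bromide and partial lactone cleavage. The fallback sets out from 11. The alcohol is masked with Ac2O/pyridine/DMAP as (6S)-1-[(3R)-6,8-dimethoxy-1-oxoisochroman-3-yl]undecan-6-yl acetate F5. Demethylation with BBr3 (CH2Cl2, −78 → 0 °C) then gives (6S)-1-[(3R)-6,8-dihydroxy-1-oxoisochroman-3-yl]undecan-6-yl acetate F6. The acetate is removed with K2CO3 in MeOH at rt, and acidification re-closes any opened lactone. The fallback comes back to the route at 12.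

Step 3 (dianion allylation). The risks are incomplete benzylic deprotonation of the electron-rich carboxylate, ring lithiation between the two methoxy groups, and O-allylation. The fallback sets out from 5. The acid is esterified with MeI/K2CO3 in DMF to methyl 2,4-dimethoxy-6-methylbenzoate F1. Lateral lithiation of this ester with LiN(iPr)2 (THF, −78 °C) and alkylation with allyl bromide 6 gives methyl 2-(but-3-en-1-yl)-4,6-dimethoxybenzoate F2. The hindered ester is saponified with KOH in DMSO/H2O at 80 °C and acidified. The fallback comes back to the route at 8.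

**Further compounds**
F1 | step 3 | methyl 2,4-dimethoxy-6-methylbenzoate | COC(=O)c1c(C)cc(OC)cc1OC
F2 | step 3 | methyl 2-(but-3-en-1-yl)-4,6-dimethoxybenzoate | COC(=O)c1c(CCC=C)cc(OC)cc1OC
F3 | step 4 | [2-(but-3-en-1-yl)-4,6-dimethoxyphenyl]methanol | OCc1c(CCC=C)cc(OC)cc1OC
F4 | step 4 | (S)-6,8-dimethoxy-3-vinylisochroman | C=C[C@@H]1Cc2cc(OC)cc(OC)c2CO1
F5 | step 6 | (6S)-1-[(3R)-6,8-dimethoxy-1-oxoisochroman-3-yl]undecan-6-yl acetate | CCCCC[C@H](OC(C)=O)CCCCC[C@@H]1Cc2cc(OC)cc(OC)c2C(=O)O1
F6 | step 6 | (6S)-1-[(3R)-6,8-dihydroxy-1-oxoisochroman-3-yl]undecan-6-yl acetate | CCCCC[C@H](OC(C)=O)CCCCC[C@@H]1Cc2cc(O)cc(O)c2C(=O)O1
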